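**Retrosynthetic overview**
1. Target 13 ⇐ desilylation and isopropylidene Wittig on aldehyde 11 ⇐ DIBAL reduction of the seven-membered aryl lactone 10. The lactone C=O becomes the prenyl CH= and the lactone O is the 7-OH.
2. 10 ⇐ key bond ArCH2–C2'' by carbene-catalysed homoenolate addition of dienal 8 to o-quinone methide 9. Both carbons are natively electrophilic, and this step sets the only stereocenter.
3. 9 ⇐ Mannich-base methiodide 5 ⇐ kaempferol 1 (C8 aminomethylation, 3,4'-O-silylation). 8 ⇐ methacrolein + formylmethylene ylide.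
4. Rings: the A, C and B rings come intact from kaempferol. The only ring formed is the temporary seven-membered lactone (step 5), opened again in steps 6–7.

Assumption: the stereocenter in the SMILES is read as (S), i.e. 8-[(2S)-lavandulyl]kaempferol; both antipodes of the triazolium precatalyst are commercial, the one giving (4R)-10 is used, and its sense of induction is confirmed on the first run.

**Step 1**
Reactants: 1 kaempferol
Product: 2 8-[(dimethylamino)methyl]kaempferol
Conditions: CH2(NMe2)2 (1.1 equiv), i-PrOH/1,4-dioxane, 80 °C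
Reagents that add atoms: bis(dimethylamino)methane, CN(C)CN(C)C
Why: Phenolic Mannich aminomethylation ortho to the most acidic 7-OH; C8 is expected to be favoured over C6 in 5,7-dihydroxyflavones (check by HMBC, remove any C6 isomer), and the zwitterionic mono-adduct precipitates, which limits bis-alkylation.

**Step 2**
Reactants: 2 8-[(dimethylamino)methyl]kaempferol
Product: 4 bis-TBS ether: 8-[(dimethylamino)methyl]-3,4'-bis-O-(tert-butyldimethylsilyl)kaempferol (5-OH and 7-OH free), via tris-TBS ether 3 (not isolated)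
Conditions: TBSCl (3.6 equiv), imidazole, DMF, 0 °C→rt; then K2CO3 (0.3 equiv), MeOH, 0 °C, ca. 20 min
Reagents that add atoms: tert-butyldimethylsilyl chloride, CC(C)(C)[Si](C)(C)Cl
Why: Silylation covers 3-, 7- and 4'-OH (the chelated 5-OH stays free); brief carbonate methanolysis then cleaves only the 7-O-silyl ether, the one of the most acidic phenol and assisted by the neighbouring amine (selective aryl silyl ether solvolysis).

**Step 3**
Reactants: 4 bis-TBS ether
Product: 5 {[3-(TBSO)-2-(4-(TBSO)phenyl)-5,7-dihydroxy-4-oxo-4H-chromen-8-yl]methyl}trimethylammonium iodide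
Conditions: MeI (3 equiv), MeCN, rt, dark
Reagents that add atoms: iodomethane, CI
Why: Menshutkin N-quaternisation turns the benzylic amine into a leaving group; without added base the phenols are not methylated.

**Step 4**
Reactants: 6 methacrolein; 7 (triphenylphosphoranylidene)acetaldehyde
Product: 8 (2E)-4-methylpenta-2,4-dienal
Conditions: 6 (2 equiv), CH2Cl2, rt→40 °C; distil
Reagents that add atoms: none
Why: Wittig two-carbon homologation with a stabilised ylide gives the E-enal; excess methacrolein suppresses a second homologation.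

**Step 5**
Reactants: 5 ammonium iodide; 8 (2E)-4-methylpenta-2,4-dienal
Product: 10 (4R)-lactone: 3,4'-bis-O-TBS-kaempferol with O7 and C8 bridged by O–C(=O)–CH2–CH(isopropenyl)–CH2 (a 4-(prop-1-en-2-yl)-4,5-dihydro-oxepin-2(3H)-one ring), via o-quinone methide 9 (not isolated)
Conditions: chiral aminoindanol-derived N-mesityl triazolium BF4 (15 mol%), K2CO3 (2.2 equiv), 4 Å MS, THF, 0 °C→rt; 8 (2 equiv) added slowly
Reagents that add atoms: none
Why: N-heterocyclic-carbene homoenolate formal [4+3] annulation (known reaction class, untested on this dienal and this flavonoid quinone methide): carbonate deprotonates 7-OH so NMe3 leaves to give 9, the carbene makes the enal β-carbon nucleophilic so it adds to the exocyclic CH2 of 9, and the 7-phenoxide then closes onto the acyl azolium; the stereocenter is set by the catalyst's indane wall shielding one face of the β-carbon.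

**Step 6**
Reactants: 10 (4R)-lactone
Product: 11 (3R)-3-{[3-(TBSO)-2-(4-(TBSO)phenyl)-5,7-dihydroxy-4-oxo-4H-chromen-8-yl]methyl}-4-methylpent-4-enal (open hydroxy-aldehyde, in equilibrium with its seven-membered lactol)
Conditions: DIBAL-H (2.3 equiv), CH2Cl2, −78 °C; Rochelle salt work-up
Reagents that add atoms: none
Why: Partial reduction of an activated aryl ester, whose aluminium lactolate is stable at −78 °C; the flavone carbonyl is a vinylogous ester held as the 5-O-aluminium chelate and should not be reduced; the stereocenter is β to the carbonyl and untouched.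

**Step 7**
Reactants: 11 aldehyde
Product: 13 8-[(2S)-5-methyl-2-(prop-1-en-2-yl)hex-4-en-1-yl]kaempferol (target), via bis-TBS ether 12 (not isolated)
Conditions: i-PrPPh3+ I− (5 equiv), KHMDS (4.8 equiv), THF, 0 °C; add 11, −78 °C→rt (degassed); then AcOH, TBAF (3 equiv), 0 °C→rt
Reagents that add atoms: isopropyltriphenylphosphonium iodide, CC(C)[P+](c1ccccc1)(c1ccccc1)c1ccccc1.[I-]
Why: Wittig olefination with the non-stabilised isopropylidene ylide (excess covers the two phenols) builds the prenyl terminus and frees 7-OH; fluoride then removes both aryl silyl ethers without acid, so the lavandulyl group cannot cyclise onto 7-OH; the stereocenter carries no acidic hydrogen.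

**Compound list**
1 | kaempferol | O=c1c(O)c(-c2ccc(O)cc2)oc2cc(O)cc(O)c12 | starting material
2 | 8-[(dimethylamino)methyl]kaempferol | CN(C)Cc1c(O)cc(O)c2c(=O)c(O)c(-c3ccc(O)cc3)oc12 | intermediate
3 | 8-[(dimethylamino)methyl]-3,7,4'-tris-O-TBS-kaempferol | CN(C)Cc1c(O[Si](C)(C)C(C)(C)C)cc(O)c2c(=O)c(O[Si](C)(C)C(C)(C)C)c(-c3ccc(O[Si](C)(C)C(C)(C)C)cc3)oc12 | intermediate (not isolated)
4 | 8-[(dimethylamino)methyl]-3,4'-bis-O-TBS-kaempferol | CN(C)Cc1c(O)cc(O)c2c(=O)c(O[Si](C)(C)C(C)(C)C)c(-c3ccc(O[Si](C)(C)C(C)(C)C)cc3)oc12 | intermediate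
5 | {[3-(TBSO)-2-(4-(TBSO)phenyl)-5,7-dihydroxy-4-oxo-4H-chromen-8-yl]methyl}trimethylammonium iodide | C[N+](C)(C)Cc1c(O)cc(O)c2c(=O)c(O[Si](C)(C)C(C)(C)C)c(-c3ccc(O[Si](C)(C)C(C)(C)C)cc3)oc12.[I-] | intermediate
6 | methacrolein | C=C(C)C=O | starting material
7 | (triphenylphosphoranylidene)acetaldehyde | O=CC=P(c1ccccc1)(c1ccccc1)c1ccccc1 | starting material
8 | (2E)-4-methylpenta-2,4-dienal | C=C(C)/C=C/C=O | intermediate
9 | o-quinone methide: 3-(TBSO)-2-(4-(TBSO)phenyl)-5-hydroxy-8-methylidene-chromene-4,7(8H)-dione | C=C1C(=O)C=C(O)C2=C1OC(c1ccc(O[Si](C)(C)C(C)(C)C)cc1)=C(O[Si](C)(C)C(C)(C)C)C2=O | intermediate (not isolated)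
10 | (4R)-lactone (O7/C8-fused 4-isopropenyl-4,5-dihydro-oxepin-2(3H)-one of 3,4'-bis-O-TBS-kaempferol) | C=C(C)[C@H]1CC(=O)Oc2cc(O)c3c(=O)c(O[Si](C)(C)C(C)(C)C)c(-c4ccc(O[Si](C)(C)C(C)(C)C)cc4)oc3c2C1 | intermediate
11 | (3R)-3-{[3,4'-bis(TBSO)-5,7-dihydroxyflavon-8-yl]methyl}-4-methylpent-4-enal | C=C(C)[C@@H](CC=O)Cc1c(O)cc(O)c2c(=O)c(O[Si](C)(C)C(C)(C)C)c(-c3ccc(O[Si](C)(C)C(C)(C)C)cc3)oc12 | intermediate
12 | 8-[(2S)-5-methyl-2-(prop-1-en-2-yl)hex-4-en-1-yl]-3,4'-bis-O-TBS-kaempferol | C=C(C)[C@@H](CC=C(C)C)Cc1c(O)cc(O)c2c(=O)c(O[Si](C)(C)C(C)(C)C)c(-c3ccc(O[Si](C)(C)C(C)(C)C)cc3)oc12 | intermediate (not isolated)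
13 | 8-[(2S)-5-methyl-2-(prop-1-en-2-yl)hex-4-en-1-yl]kaempferol | C=C(C)[C@@H](CC=C(C)C)Cc1c(O)cc(O)c2c(=O)c(O)c(-c3ccc(O)cc3)oc12 | target

**Step count**
Total steps: 7. Longest linear sequence: 6 (steps 1, 2, 3, 5, 6, 7 from kaempferol); step 4 is a one-step side branch.

**Three steps most likely to fail**

Step 5 (annulation). Risks: the quinone methide may alkylate the carbene, the dienal may react at its δ-carbon or as an acyl anion, and the enantioselectivity is unproven on this substrate. The fallback sets out from 5 and comes back at 12. Ammonium salt 5 is treated with K2CO3 to give 9 in the presence of 6-methylhept-5-en-2-one (sulcatone) and a chiral primary amine catalyst (9-amino-9-deoxy-epi-cinchona type, with acid co-catalyst). Enamine α-alkylation at the internal CH2 of the ketone gives 8-[(2S)-2-acetyl-5-methylhex-4-en-1-yl]-3,4'-bis-O-TBS-kaempferol F1. Methylenation of F1 with Ph3P=CH2 (or Zn/CH2Br2/TiCl4 if epimerisation is seen) gives 12, which is desilylated as in step 7.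

Step 2 (selective 7-O-desilylation). Risks: loss of the 4'-O-silyl group as well, or incomplete cleavage. The fallback sets out from 3, isolated this time, and comes back at 9 and hence 10. Tris-TBS ether 3 is quaternised with MeI to {[3,7-bis(TBSO)-2-(4-(TBSO)phenyl)-5-hydroxy-4-oxo-4H-chromen-8-yl]methyl}trimethylammonium iodide F2. In the annulation, CsF (1.05 equiv) with 18-crown-6 and a catalytic acetate base replaces K2CO3, so fluoride removes the 7-O-silyl group next to the ammonium in situ, NMe3 is expelled and 9 forms in the flask.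

Step 6 (DIBAL). Risks: over-reduction to the diol or reduction of the pyrone. The fallback sets out from 10 and comes back at 11. Lactone 10 is opened with MeNH(OMe)·HCl/i-PrMgCl (THF, −20 °C) to (3R)-N-methoxy-N,4-dimethyl-3-{[3,4'-bis(TBSO)-5,7-dihydroxyflavon-8-yl]methyl}pent-4-enamide F3. Reduction of F3 with LiAlH4 or DIBAL-H at −78 °C stops at the chelated aminal and gives 11 on work-up.

**Further compounds**
F1 | step 5 | 8-[(2S)-2-acetyl-5-methylhex-4-en-1-yl]-3,4'-bis-O-TBS-kaempferol | CC(=O)[C@@H](CC=C(C)C)Cc1c(O)cc(O)c2c(=O)c(O[Si](C)(C)C(C)(C)C)c(-c3ccc(O[Si](C)(C)C(C)(C)C)cc3)oc12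
F2 | step 2 | {[3,7-bis(TBSO)-2-(4-(TBSO)phenyl)-5-hydroxy-4-oxo-4H-chromen-8-yl]methyl}trimethylammonium iodide | C[N+](C)(C)Cc1c(O[Si](C)(C)C(C)(C)C)cc(O)c2c(=O)c(O[Si](C)(C)C(C)(C)C)c(-c3ccc(O[Si](C)(C)C(C)(C)C)cc3)oc12.[I-]
F3 | step 6 | (3R)-N-methoxy-N,4-dimethyl-3-{[3,4'-bis(TBSO)-5,7-dihydroxyflavon-8-yl]methyl}pent-4-enamide | C=C(C)[C@@H](CC(=O)N(C)OC)Cc1c(O)cc(O)c2c(=O)c(O[Si](C)(C)C(C)(C)C)c(-c3ccc(O[Si](C)(C)C(C)(C)C)cc3)oc12
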